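**Retrosynthetic overview**

1. The tiglate (primary CH2–O) and the angelate (phenol O) are ester disconnections. The oxirane O–CH2 bond is cut back to a tertiary alcohol and a CH2Br group (3-exo-tet closure).
2. Feature used: the phenol oxygen sits on the ring carbon ortho to the one that carries the quaternary oxirane carbon. The chain O(phenol)–C(aryl)–C(aryl)–C(quaternary), one carbonate carbon and its carbonyl oxygen therefore make a six-membered 1,3-dioxin-2-one ring fused to the benzene ring.
3. Key disconnection: the tertiary C–O bond and the C–Br bond of that 4H-1,3-benzodioxin-2-one (13) come from a catalytic enantioselective bromocarbonation of aryl tert-butyl carbonate 11. This sets the only stereocentre.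
4. Carbonate 11 comes from phenol 9 and Boc2O. Phenol 9 comes from Suzuki coupling of 2-bromo-4-methoxy-5-methylphenol (3) with the α-boryl allyl silyl ether 8.
5. Ring order: the benzene ring is bought. The benzodioxinone ring is closed in step 6 and opened reductively in step 7, so that no free phenoxide ever sits next to CH2Br or the oxirane. The oxirane is closed in step 9, after the phenol has been acylated.

Key step: step 6

Assumption: one of the pseudo-enantiomers (DHQD)2PHAL and (DHQ)2PHAL is taken to deliver the (S)-carbonate 13; the sense of induction of a new reaction cannot be known in advance, and the first run shows which of the two leads to 13.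
Assumption: angelic anhydride and tigloyl chloride are taken as purchased reagents.

**Route**

Step 1
Reactants: 1 4-methoxy-3-methylphenol; 2 N-bromosuccinimide
Product: 3 2-bromo-4-methoxy-5-methylphenol
Conditions: NBS (1.0 equiv), i-Pr2NH (10 mol%), CH2Cl2, 0 °C
Reagents that add atoms: N-bromosuccinimide (2), O=C1CCC(=O)N1Br
Why: Electrophilic aromatic bromination directed ortho by the free hydroxyl under amine catalysis, where the open ortho position (para to the methyl group) should be taken in preference to the one flanked by OH and CH3 and to the position activated only by the methoxy group.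

Step 2
Reactants: 4 2-bromoprop-2-en-1-ol; 5 tert-butyl(chloro)dimethylsilane
Product: 6 tert-butyl[(2-bromoprop-2-en-1-yl)oxy]dimethylsilane
Conditions: TBSCl, imidazole, CH2Cl2, 0 °C → rt
Reagents that add atoms: tert-butyl(chloro)dimethylsilane (5), CC(C)(C)[Si](C)(C)Cl
Why: Standard imidazole-promoted silylation of a primary alcohol (silyl ether formation).

Step 3
Reactants: 6 tert-butyl[(2-bromoprop-2-en-1-yl)oxy]dimethylsilane; 7 bis(pinacolato)diboron
Product: 8 tert-butyl(dimethyl){[2-(4,4,5,5-tetramethyl-1,3,2-dioxaborolan-2-yl)prop-2-en-1-yl]oxy}silane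
Conditions: B2pin2 (1.1 equiv), PdCl2(PPh3)2 (3 mol%), PPh3 (6 mol%), KOPh (1.5 equiv), PhMe, 50 °C
Reagents that add atoms: bis(pinacolato)diboron (7), CC1(C)OB(OC1(C)C)B1OC(C)(C)C(C)(C)O1
Why: Miyaura borylation of an alkenyl bromide under the phenoxide-base conditions developed for 1-alkenyl halides, chosen because it avoids a 2-lithioallyl silyl ether that could undergo retro-Brook silyl migration.

Step 4
Reactants: 3 2-bromo-4-methoxy-5-methylphenol; 8 tert-butyl(dimethyl){[2-(4,4,5,5-tetramethyl-1,3,2-dioxaborolan-2-yl)prop-2-en-1-yl]oxy}silane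
Product: 9 2-[3-({[tert-butyl(dimethyl)silyl]oxy})prop-1-en-2-yl]-4-methoxy-5-methylphenol
Conditions: Pd(OAc)2 (3 mol%), SPhos (6 mol%), K3PO4 (3 equiv), PhMe/H2O (10:1), 80 °C
Reagents that add atoms: none
Why: Suzuki–Miyaura coupling, in which the electron-rich biaryl phosphine allows oxidative addition into the electron-rich ortho-bromophenol and the free phenol is tolerated under phosphate base.

Step 5
Reactants: 9 2-[3-({[tert-butyl(dimethyl)silyl]oxy})prop-1-en-2-yl]-4-methoxy-5-methylphenol; 10 di-tert-butyl dicarbonate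
Product: 11 tert-butyl {2-[3-({[tert-butyl(dimethyl)silyl]oxy})prop-1-en-2-yl]-4-methoxy-5-methylphenyl} carbonate
Conditions: Boc2O (1.2 equiv), DMAP (5 mol%), MeCN, rt
Reagents that add atoms: di-tert-butyl dicarbonate (10), CC(C)(C)OC(=O)OC(=O)OC(C)(C)C
Why: DMAP-catalysed O-acylation of a phenol with Boc2O (carbonate formation), which installs the tethered nucleophile and lowers the electron density of the ring before the bromination.

Step 6
Reactants: 11 tert-butyl {2-[3-({[tert-butyl(dimethyl)silyl]oxy})prop-1-en-2-yl]-4-methoxy-5-methylphenyl} carbonate; 2 N-bromosuccinimide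
Product: 13 (4S)-4-(bromomethyl)-4-({[tert-butyl(dimethyl)silyl]oxy}methyl)-6-methoxy-7-methyl-4H-1,3-benzodioxin-2-one, via dioxocarbenium ion 12 (not isolated)
Conditions: NBS (1.1 equiv), (DHQD)2PHAL or (DHQ)2PHAL (10 mol%, pseudo-enantiomer giving the 4S configuration), PhMe/CHCl3 (1:1), −60 °C, dark
Reagents that add atoms: N-bromosuccinimide (2), O=C1CCC(=O)N1Br
Why: Proposed new method: the quinuclidine nitrogen of the catalyst takes up Br+ from NBS and passes it to the terminal CH2 of the 1,1-disubstituted aryl alkene, which builds positive charge at the carbon bearing the aryl and CH2OTBS groups; the carbonyl oxygen of the aryl tert-butyl carbonate adds to that carbon anti to bromine, and cation 12 loses its tert-butyl group as 2-methylpropene to the succinimide anion. The closest known reactions are cinchona-dimer-catalysed enantioselective halolactonisations of 1,1-disubstituted aryl alkenes and the substrate-controlled halocyclisation of homoallylic tert-butyl carbonates; an aryl carbonate has not served as the nucleophile in a catalytic enantioselective bromocyclisation. The six-membered 1,3-dioxin-2-one ring closes in the 6-exo mode, with the CH2Br carbon left outside the ring. The single new stereocentre, quaternary C4, is set by the catalyst, which must choose the alkene face at which the C–O bond forms, since the substrate carries no other stereo-element. Markovnikov regiochemistry follows from stabilisation of the tertiary benzylic cation by the aryl ring and its para-methyl group, and chemoselectivity for the alkene over the methoxy-activated ring is secured by the electron-withdrawing carbonate on the ring, one equivalent of NBS, low temperature and exclusion of light.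

Step 7
Reactants: 13 (4S)-4-(bromomethyl)-4-({[tert-butyl(dimethyl)silyl]oxy}methyl)-6-methoxy-7-methyl-4H-1,3-benzodioxin-2-one
Product: 14 (2S)-1-bromo-3-{[tert-butyl(dimethyl)silyl]oxy}-2-(2-hydroxy-5-methoxy-4-methylphenyl)propan-2-ol
Conditions: DIBAL-H (4 equiv), CH2Cl2, −78 → −40 °C; then aq. potassium sodium tartrate
Reagents that add atoms: none
Why: Reductive cleavage of a carbonate by hydride transfer, in which the carbonate carbon leaves as methanol and both oxygens stay bound to aluminium until the neutral work-up, so that no nucleophilic phenoxide meets the CH2Br group and no bond to the stereocentre is touched.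

Step 8
Reactants: 14 (2S)-1-bromo-3-{[tert-butyl(dimethyl)silyl]oxy}-2-(2-hydroxy-5-methoxy-4-methylphenyl)propan-2-ol; 15 (2Z)-2-methylbut-2-enoic anhydride (angelic anhydride)
Product: 17 2-[(2S)-1-bromo-3-{[tert-butyl(dimethyl)silyl]oxy}-2-hydroxypropan-2-yl]-4-methoxy-5-methylphenyl (2Z)-2-methylbut-2-enoate, via lithium phenoxide 16 (not isolated)
Conditions: LiHMDS (1.0 equiv), THF, −78 °C; then angelic anhydride (1.2 equiv), −78 → 0 °C; aq. NH4Cl
Reagents that add atoms: angelic anhydride (15), C/C=C(/C)C(=O)OC(=O)/C(C)=C\C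
Why: Chemoselective O-acylation of a phenoxide by an anhydride, where one equivalent of base deprotonates only the phenol (far more acidic than the tertiary alcohol) and the low-temperature amide-base/anhydride protocol transfers the angeloyl group without Z-to-E isomerisation.

Step 9
Reactants: 17 2-[(2S)-1-bromo-3-{[tert-butyl(dimethyl)silyl]oxy}-2-hydroxypropan-2-yl]-4-methoxy-5-methylphenyl (2Z)-2-methylbut-2-enoate
Product: 19 2-[(2R)-2-({[tert-butyl(dimethyl)silyl]oxy}methyl)oxiran-2-yl]-4-methoxy-5-methylphenyl (2Z)-2-methylbut-2-enoate, via sodium alkoxide 18 (not isolated)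
Conditions: NaH (1.1 equiv), THF, 0 °C
Reagents that add atoms: none
Why: Intramolecular Williamson etherification (bromohydrin to oxirane), in which the tertiary alkoxide displaces bromide at CH2 in a fast 3-exo-tet closure, so the quaternary centre keeps its configuration and its descriptor changes from S to R only because the CIP priorities change.

Step 10
Reactants: 19 2-[(2R)-2-({[tert-butyl(dimethyl)silyl]oxy}methyl)oxiran-2-yl]-4-methoxy-5-methylphenyl (2Z)-2-methylbut-2-enoate
Product: 20 2-[(2S)-2-(hydroxymethyl)oxiran-2-yl]-4-methoxy-5-methylphenyl (2Z)-2-methylbut-2-enoate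
Conditions: TBAF (1.5 equiv), AcOH (1.5 equiv), THF, 0 °C → rt
Reagents that add atoms: none
Why: Fluoride-mediated desilylation buffered with acetic acid, so that the liberated primary alcohol is never an alkoxide that could take over the angeloyl group or open the oxirane (the descriptor changes from R to S by CIP priority only).

Step 11
Reactants: 20 2-[(2S)-2-(hydroxymethyl)oxiran-2-yl]-4-methoxy-5-methylphenyl (2Z)-2-methylbut-2-enoate; 21 (2E)-2-methylbut-2-enoyl chloride (tigloyl chloride)
Product: 22 2-[(2R)-2-({[(2E)-2-methylbut-2-enoyl]oxy}methyl)oxiran-2-yl]-4-methoxy-5-methylphenyl (2Z)-2-methylbut-2-enoate (CNP0103045.2)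
Conditions: tigloyl chloride (1.5 equiv), Et3N (2 equiv), DMAP (5 mol%), CH2Cl2, 0 °C
Reagents that add atoms: tigloyl chloride (21), C/C=C(\C)C(=O)Cl
Why: DMAP-catalysed acylation of a primary alcohol with an acid chloride, where the E-configured tiglate is the thermodynamically stable isomer and the basic medium protects the acid-sensitive tertiary benzylic oxirane.

**Compound list**

1 | 4-methoxy-3-methylphenol | COc1ccc(O)cc1C | starting material
2 | N-bromosuccinimide | O=C1CCC(=O)N1Br | starting material
3 | 2-bromo-4-methoxy-5-methylphenol | Oc1cc(C)c(OC)cc1Br | intermediate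
4 | 2-bromoprop-2-en-1-ol | OCC(Br)=C | starting material
5 | tert-butyl(chloro)dimethylsilane | CC(C)(C)[Si](C)(C)Cl | starting material
6 | tert-butyl[(2-bromoprop-2-en-1-yl)oxy]dimethylsilane | C=C(Br)CO[Si](C)(C)C(C)(C)C | intermediate
7 | bis(pinacolato)diboron | CC1(C)OB(OC1(C)C)B1OC(C)(C)C(C)(C)O1 | starting material
8 | tert-butyl(dimethyl){[2-(4,4,5,5-tetramethyl-1,3,2-dioxaborolan-2-yl)prop-2-en-1-yl]oxy}silane | C=C(CO[Si](C)(C)C(C)(C)C)B1OC(C)(C)C(C)(C)O1 | intermediate
9 | 2-[3-({[tert-butyl(dimethyl)silyl]oxy})prop-1-en-2-yl]-4-methoxy-5-methylphenol | C=C(CO[Si](C)(C)C(C)(C)C)c1cc(OC)c(C)cc1O | intermediate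
10 | di-tert-butyl dicarbonate | CC(C)(C)OC(=O)OC(=O)OC(C)(C)C | starting material
11 | tert-butyl {2-[3-({[tert-butyl(dimethyl)silyl]oxy})prop-1-en-2-yl]-4-methoxy-5-methylphenyl} carbonate | C=C(CO[Si](C)(C)C(C)(C)C)c1cc(OC)c(C)cc1OC(=O)OC(C)(C)C | intermediate
12 | (4S)-4-(bromomethyl)-2-tert-butoxy-4-({[tert-butyl(dimethyl)silyl]oxy}methyl)-6-methoxy-7-methyl-4H-1,3-benzodioxin-2-ylium ion | BrC[C@]1(CO[Si](C)(C)C(C)(C)C)OC(OC(C)(C)C)=[O+]c2cc(C)c(OC)cc21 | intermediate
13 | (4S)-4-(bromomethyl)-4-({[tert-butyl(dimethyl)silyl]oxy}methyl)-6-methoxy-7-methyl-4H-1,3-benzodioxin-2-one | BrC[C@]1(CO[Si](C)(C)C(C)(C)C)OC(=O)Oc2cc(C)c(OC)cc21 | intermediate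
14 | (2S)-1-bromo-3-{[tert-butyl(dimethyl)silyl]oxy}-2-(2-hydroxy-5-methoxy-4-methylphenyl)propan-2-ol | BrC[C@@](O)(CO[Si](C)(C)C(C)(C)C)c1cc(OC)c(C)cc1O | intermediate
15 | (2Z)-2-methylbut-2-enoic anhydride (angelic anhydride) | C/C=C(/C)C(=O)OC(=O)/C(C)=C\C | starting material
16 | lithium 2-[(2S)-1-bromo-3-{[tert-butyl(dimethyl)silyl]oxy}-2-hydroxypropan-2-yl]-4-methoxy-5-methylphenolate | BrC[C@@](O)(CO[Si](C)(C)C(C)(C)C)c1cc(OC)c(C)cc1[O-].[Li+] | intermediate
17 | 2-[(2S)-1-bromo-3-{[tert-butyl(dimethyl)silyl]oxy}-2-hydroxypropan-2-yl]-4-methoxy-5-methylphenyl (2Z)-2-methylbut-2-enoate | BrC[C@@](O)(CO[Si](C)(C)C(C)(C)C)c1cc(OC)c(C)cc1OC(=O)/C(C)=C\C | intermediate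
18 | sodium (2S)-1-bromo-3-{[tert-butyl(dimethyl)silyl]oxy}-2-{5-methoxy-4-methyl-2-[(2Z)-2-methylbut-2-enoyloxy]phenyl}propan-2-olate | BrC[C@@]([O-])(CO[Si](C)(C)C(C)(C)C)c1cc(OC)c(C)cc1OC(=O)/C(C)=C\C.[Na+] | intermediate
19 | 2-[(2R)-2-({[tert-butyl(dimethyl)silyl]oxy}methyl)oxiran-2-yl]-4-methoxy-5-methylphenyl (2Z)-2-methylbut-2-enoate | C/C=C(/C)C(=O)Oc1cc(C)c(OC)cc1[C@]1(CO[Si](C)(C)C(C)(C)C)CO1 | intermediate
20 | 2-[(2S)-2-(hydroxymethyl)oxiran-2-yl]-4-methoxy-5-methylphenyl (2Z)-2-methylbut-2-enoate | C/C=C(/C)C(=O)Oc1cc(C)c(OC)cc1[C@]1(CO)CO1 | intermediate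
21 | (2E)-2-methylbut-2-enoyl chloride (tigloyl chloride) | C/C=C(\C)C(=O)Cl | starting material
22 | 2-[(2R)-2-({[(2E)-2-methylbut-2-enoyl]oxy}methyl)oxiran-2-yl]-4-methoxy-5-methylphenyl (2Z)-2-methylbut-2-enoate | C/C=C(/C)C(=O)Oc1cc(C)c(OC)cc1[C@]1(COC(=O)/C(C)=C/C)CO1 | target

**Step count**

Total steps: 11. Longest linear sequence: 10 steps (from 2-bromoprop-2-en-1-ol 4 through steps 2–11); 9 steps from phenol 1.

**Steps most likely to fail**

Step 6 (proposed new method). Enantioface discrimination may be poor because the carbonate offers the catalyst no hydrogen-bond donor. Bromination of the methoxy-activated ring, or loss of a proton from the benzylic cation before the carbonate closes, may also take over. The fallback uses known chemistry, sets out from 9 and rejoins the route at 20, bypassing steps 5–10. Phenol 9 is angeloylated as in step 8 (LiHMDS, then angelic anhydride 15) to give 2-[3-({[tert-butyl(dimethyl)silyl]oxy})prop-1-en-2-yl]-4-methoxy-5-methylphenyl (2Z)-2-methylbut-2-enoate F1. The silyl ether is removed with HF·pyridine in THF/pyridine (no oxirane is present at this stage) to give the 2-aryl allylic alcohol 2-(3-hydroxyprop-1-en-2-yl)-4-methoxy-5-methylphenyl (2Z)-2-methylbut-2-enoate F2. Katsuki–Sharpless epoxidation of this 2-substituted allylic alcohol (Ti(OiPr)4, L-(+)-diethyl tartrate, t-BuOOH, 4 Å molecular sieves, CH2Cl2, −20 °C) should then give (S)-20 directly. The tartrate is chosen by the usual facial rule, the same face that gives (S)-glycidol from allyl alcohol. Step 11 completes the synthesis.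

Step 9. The tertiary alkoxide may take the angeloyl group from the neighbouring phenol oxygen through a six-membered transition state instead of closing the oxirane. The phenoxide set free would then attack CH2Br and close a dihydrobenzofuran. The fallback sets out from 14 and rejoins at 19, carrying the phenol as a silyl ether through the oxirane closure. The phenol of 14 is silylated selectively (TBSCl 5, imidazole, DMF, 0 °C) to give (2S)-1-bromo-3-{[tert-butyl(dimethyl)silyl]oxy}-2-(2-{[tert-butyl(dimethyl)silyl]oxy}-5-methoxy-4-methylphenyl)propan-2-ol F3. NaH in THF closes the oxirane to tert-butyl{[(2R)-2-(2-{[tert-butyl(dimethyl)silyl]oxy}-5-methoxy-4-methylphenyl)oxiran-2-yl]methoxy}dimethylsilane F4. The aryl silyl ether, which is far more labile than the alkyl one, is then cleaved with CsF in MeCN at 0 °C in the presence of excess angelic anhydride 15, so that the phenoxide is acylated as it forms and 19 results.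

Step 10. The liberated primary hydroxyl may pull the angeloyl group over from the phenol oxygen, or fluoride or adventitious acid may open the tertiary benzylic oxirane. The fallback sets out from 17 and rejoins at 22, moving the desilylation ahead of the oxirane closure. Silyl ether 17 is cleaved with HF·pyridine in THF/pyridine at 0 °C to give 2-[(2S)-1-bromo-2,3-dihydroxypropan-2-yl]-4-methoxy-5-methylphenyl (2Z)-2-methylbut-2-enoate F5. The primary hydroxyl is tigloylated selectively over the tertiary one (tigloyl chloride 21, pyridine, CH2Cl2, −20 °C) to give 2-[(2S)-1-bromo-2-hydroxy-3-{[(2E)-2-methylbut-2-enoyl]oxy}propan-2-yl]-4-methoxy-5-methylphenyl (2Z)-2-methylbut-2-enoate F6. The oxirane is then closed without a free alkoxide by halide abstraction with Ag2O in THF, which should give 22 directly.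

**Further compounds**

F1 | step 6 | 2-[3-({[tert-butyl(dimethyl)silyl]oxy})prop-1-en-2-yl]-4-methoxy-5-methylphenyl (2Z)-2-methylbut-2-enoate | C=C(CO[Si](C)(C)C(C)(C)C)c1cc(OC)c(C)cc1OC(=O)/C(C)=C\C
F2 | step 6 | 2-(3-hydroxyprop-1-en-2-yl)-4-methoxy-5-methylphenyl (2Z)-2-methylbut-2-enoate | C=C(CO)c1cc(OC)c(C)cc1OC(=O)/C(C)=C\C
F3 | step 9 | (2S)-1-bromo-3-{[tert-butyl(dimethyl)silyl]oxy}-2-(2-{[tert-butyl(dimethyl)silyl]oxy}-5-methoxy-4-methylphenyl)propan-2-ol | BrC[C@@](O)(CO[Si](C)(C)C(C)(C)C)c1cc(OC)c(C)cc1O[Si](C)(C)C(C)(C)C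
F4 | step 9 | tert-butyl{[(2R)-2-(2-{[tert-butyl(dimethyl)silyl]oxy}-5-methoxy-4-methylphenyl)oxiran-2-yl]methoxy}dimethylsilane | CC(C)(C)[Si](C)(C)Oc1cc(C)c(OC)cc1[C@]1(CO[Si](C)(C)C(C)(C)C)CO1
F5 | step 10 | 2-[(2S)-1-bromo-2,3-dihydroxypropan-2-yl]-4-methoxy-5-methylphenyl (2Z)-2-methylbut-2-enoate | BrC[C@@](O)(CO)c1cc(OC)c(C)cc1OC(=O)/C(C)=C\C
F6 | step 10 | 2-[(2S)-1-bromo-2-hydroxy-3-{[(2E)-2-methylbut-2-enoyl]oxy}propan-2-yl]-4-methoxy-5-methylphenyl (2Z)-2-methylbut-2-enoate | BrC[C@@](O)(COC(=O)/C(C)=C/C)c1cc(OC)c(C)cc1OC(=O)/C(C)=C\C
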